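My vessel was to be closed, stirred and isothermal, charged with left-handed substrate and right-handed substrate as a racemate, partner, the single-handed free catalyst, racemization catalyst and added ligand, and I had the earlier runs to go on.

| setting | ochre | green | red | flask |
|---|---|---|---|---|
| left-handed substrate | 40 mM | 40 mM | 60 mM | 40 mM |
| right-handed substrate | 40 mM | 40 mM | 60 mM | 40 mM |
| partner | 3 equiv | 3 equiv | 3 equiv | 3.00 equiv |
| free catalyst | 2.5 mol% | 3.8 mol% | 5 mol% | 5 mol% |
| racemization catalyst | 9 mol% | 9 mol% | 9 mol% | 9 mol% |
| added ligand | 4.5 mM | 4.5 mM | 4.5 mM | 4.5 mM |
| remark | run made earlier | run made earlier | run made earlier |  |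
| time |  |  |  | 12 h |

- ochre (time / h: left-handed product / %, right-handed product / %): 1.00: 19.1, 6.3; 3.00: 30.5, 18.2; 5.00: 36.2, 21.6; 8.00: 42.2, 24.2; 12.0: 43.8, 30.0; 15.0: 45.3, 27.6
- green (time / h: left-handed product / %, right-handed product / %): 1.00: 23.8, 12.5; 2.00: 34.2, 18.6; 3.00: 36.5, 22.8; 5.00: 41.7, 26.5; 8.00: 46.0, 30.5; 15.0: 48.9, 34.1
- red (time / h: left-handed product / %, right-handed product / %): 1.00: 38.1, 23.1; 2.00: 44.9, 32.9; 4.00: 48.4, 41.5; 8.00: 52.1, 44.1; 15.0: 49.9, 45.6

(readings scatter by 1 percentage point)

- free catalyst is single-handed; left-handed substrate and right-handed substrate are mirror images of each other, charged as a racemate, each of them at the stated concentration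
- an excess is the difference of the two amounts in percent of their sum
- an excess is below zero if the other one leads

- left-handed product and right-handed product together, in percent of the left-handed substrate and right-handed substrate charged together, at 12 h
- excess of left-handed product over right-handed product in the product at 12 h
- whether the exchange between left-handed substrate and right-handed substrate keeps pace with the reaction: how far the product's excess at 12 h gets from its value without exchange to its value with instant exchange (above 80% keeps pace, below 20% hardly takes part, else lags behind)

First I asked how sharply free catalyst told the hands apart. From red at 1.00 h I read 2.32 as the selectivity factor s, the logarithm of the fraction of its own charge left to left-handed substrate, divided by the same logarithm for right-handed substrate. So the product should start at an excess near 39.7%.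

Did exchange refill left-handed substrate? Instant exchange would have held the excess near that value, but red at 15.0 h read only 4.50%. So I judged that exchange hardly took part, and took the left-handed fraction as the right-handed fraction raised to the power s.

How far would the flask get in 12 h? I counted loading times time as the clock, and the flask's was 1.05 times that of green at 15.0 h. Green's reading of right-handed product implied 31.8% of its right-handed substrate left, so raising this to that factor gave 29.9% for the flask, and s then gave 6.13% of the left-handed. My reckoning was a yield of 82.0% and an excess of 14.5%.

The forecast read the runs thus: “The runs behave like a plain kinetic resolution”. It gave 87% (83% to 91%), an excess of 12% (8% to 17%), and hardly takes part. My yield stood below its low end, while my excess lay inside its range.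

The flask gave 87.0% at an excess of 14.6%, and the exchange: hardly takes part, 9.3% of the way.

    left-handed substrate + racemization catalyst ⇌ right-handed substrate + racemization catalyst, rate k1*[racemization catalyst]*[left-handed substrate] forward; the back reaction follows from the equilibrium constant (k = 0.00150 M⁻¹ s⁻¹)
    partner + free catalyst + left-handed substrate → free catalyst + left-handed product (k = 1.70 M⁻² s⁻¹)
    partner + free catalyst + right-handed substrate → free catalyst + right-handed product (k = 0.710 M⁻² s⁻¹)
    2 partner → homo dimer (k = 1.20 × 10⁻⁴ M⁻¹ s⁻¹)
    free catalyst + added ligand ⇌ idle complex, settled at all times (K = 88.0 M⁻¹)
    partner → decomposed reagent (k = 1.80 × 10⁻⁵ s⁻¹)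

The flask kept 21% of its right-handed substrate, from which s put the left-handed rest at 2.56%, but the flask kept 5.4%, and that rest was the reading to watch. The neighbour flask with 0.750 equiv of partner kept 0.56% of its partner and gave a yield of 31.5%. Its right-handed rest of 76% gave by s a left-handed rest of 53.0% against the simulated 61%, and a product excess of 32.4% against the simulated 35.2%.

The numbers in the tables were generated by integration with constants of no real substance, noise included.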